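**Retrosynthetic overview**

1. The dihydropyranone ring is closed last, at C3=C4, by intramolecular Wittig olefination of an ester ylide onto a C4 aldehyde. The same operation first makes C5–C6 (catalytic asymmetric cross-aldol of acetaldehyde onto a C6 ynal) and O1–C2 (addition of the new C6–OH to Ph3P=C=C=O), so C2–C5 and the C6 stereocentre come from three components.
2. Enabling feature: in the lactone ring, O1–C6–C5–C4 is an aldol (β-oxy aldehyde) array and C3=C4 is necessarily cis inside the six-membered ring. C6 also carries C1' of the Z-olefin, which can be carried as an sp carbon, so the C6 aldehyde (an ynal) has no α-hydrogen and the Z-olefin follows by semihydrogenation.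
3. Side chain: C8' and C6' are relayed from the single chiral-pool centre C4' [(S)-epichlorohydrin] by a 1,5-anti boron aldol (C7'–C8') and an Evans–Tishchenko reaction (6',8'-anti, acetate placed on O8' in the same step).
4. C2'–C3' comes from acetylide opening of an epoxide, C5'–C6' from alkylation of 2-methyl-1,3-dithiane (masked methyl ketone).
5. Ring order: a temporary 1,3-dioxane (p-methoxybenzylidene acetal across O4'/O6') is formed first, then the dihydropyranone; the dioxane is removed in the last step.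

Key step: step 10

Remark (numbering used in names): lactone atoms O1, C2–C6; side chain C1'–C10' counted from the ring, phenyl on C10'.

Assumption: the diarylprolinol catalyst is taken to direct the ynal face in the same sense as proline (hydrogen-bond model), so its (R)-enantiomer is specified for the 6S centre; if the sense were the opposite, the (S)-catalyst would be used with no other change.

**Route**

Step 1
Reactants: 1 (S)-epichlorohydrin; 2 2-methyl-1,3-dithiane
Product: 5 2-methyl-2-{[(2S)-oxiran-2-yl]methyl}-1,3-dithiane, via 2-lithio-2-methyl-1,3-dithiane 3 (not isolated), via lithium chlorohydrin alkoxide 4 (not isolated)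
Conditions: 2, n-BuLi, THF, −20 °C; then 1, −78 °C to rt
Reagents that add atoms: none
Why: The sulfur-stabilised carbanion opens the epoxide of 1 at its unsubstituted carbon and the chlorohydrin alkoxide then closes by intramolecular Williamson substitution (epoxide-relay alkylation of a lithiated dithiane), so the C–O stereocentre of 1 is carried over untouched and becomes C4'.

Step 2
Reactants: 5 2-methyl-2-{[(2S)-oxiran-2-yl]methyl}-1,3-dithiane; 6 tert-butyldimethyl(prop-2-yn-1-yloxy)silane
Product: 8 (2R)-6-[(tert-butyldimethylsilyl)oxy]-1-(2-methyl-1,3-dithian-2-yl)hex-4-yn-2-ol, via lithium acetylide 7 (not isolated)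
Conditions: 6, n-BuLi, THF, −78 °C; BF3·OEt2; then 5, −78 °C
Reagents that add atoms: none
Why: BF3-promoted opening of the terminal epoxide by the lithium acetylide at the less hindered carbon (Yamaguchi–Hirao alkynylation) leaves the stereocentre untouched and installs C1'–C2' at the alkyne oxidation level together with C6 as a protected carbinol.

Step 3
Reactants: 8 (2R)-6-[(tert-butyldimethylsilyl)oxy]-1-(2-methyl-1,3-dithian-2-yl)hex-4-yn-2-ol
Product: 9 tert-butyl({(5R)-5-[(4-methoxybenzyl)oxy]-6-(2-methyl-1,3-dithian-2-yl)hex-2-yn-1-yl}oxy)dimethylsilane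
Conditions: NaH, PMBCl, Bu4NI (catalytic), THF/DMF, 0 °C to rt
Reagents that add atoms: 4-methoxybenzyl chloride (PMBCl), COc1ccc(CCl)cc1
Why: Williamson etherification of the secondary alkoxide gives the p-methoxybenzyl ether, the β-alkoxy group that should direct the 1,5-anti aldol of step 5 and that can later be turned into the cyclic acetal without a new reagent-derived group.

Step 4
Reactants: 9 tert-butyl({(5R)-5-[(4-methoxybenzyl)oxy]-6-(2-methyl-1,3-dithian-2-yl)hex-2-yn-1-yl}oxy)dimethylsilane
Product: 10 (4R)-8-[(tert-butyldimethylsilyl)oxy]-4-[(4-methoxybenzyl)oxy]oct-6-yn-2-one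
Conditions: MeI, CaCO3, MeCN/H2O (9:1), 45 °C
Reagents that add atoms: water, O
Why: S-Methylation turns the dithiane into a leaving group and water then releases the methyl ketone (alkylative dithioacetal hydrolysis) under buffered conditions that the silyl ether, the PMB ether and the alkyne should tolerate.

Step 5
Reactants: 10 (4R)-8-[(tert-butyldimethylsilyl)oxy]-4-[(4-methoxybenzyl)oxy]oct-6-yn-2-one; 11 3-phenylpropanal
Product: 13 (3R,7R)-11-[(tert-butyldimethylsilyl)oxy]-3-hydroxy-7-[(4-methoxybenzyl)oxy]-1-phenylundec-9-yn-5-one, via dicyclohexylboron enolate 12 (not isolated)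
Conditions: Cy2BCl, Et3N, Et2O, 0 °C; then 11, −78 to −20 °C; then H2O2, MeOH, pH 7 buffer, 0 °C
Reagents that add atoms: none
Why: In this boron-mediated aldol reaction of a β-alkoxy methyl ketone the kinetic methyl-side boron enolate should add to the aldehyde with 1,5-anti induction from the C4' p-methoxybenzyloxy group (boat-like transition state with a formyl C–H to ether-oxygen contact), which sets C8' as R.

Step 6
Reactants: 13 (3R,7R)-11-[(tert-butyldimethylsilyl)oxy]-3-hydroxy-7-[(4-methoxybenzyl)oxy]-1-phenylundec-9-yn-5-one; 14 acetaldehyde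
Product: 15 (3R,5R,7R)-11-[(tert-butyldimethylsilyl)oxy]-5-hydroxy-7-[(4-methoxybenzyl)oxy]-1-phenylundec-9-yn-3-yl acetate
Conditions: SmI2 (0.3 equiv), CH3CHO (8 equiv), THF, −10 °C
Reagents that add atoms: none
Why: In this Evans–Tishchenko reaction the hemiacetal of the C8' hydroxyl and acetaldehyde, bound to trivalent samarium, delivers hydride intramolecularly to the C6' ketone through a chair-like six-membered transition state, which should give the 6',8'-anti relationship with the acetate regiospecifically on O8' and thereby make C6' syn to C4'.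

Step 7
Reactants: 15 (3R,5R,7R)-11-[(tert-butyldimethylsilyl)oxy]-5-hydroxy-7-[(4-methoxybenzyl)oxy]-1-phenylundec-9-yn-3-yl acetate
Product: 16 (2R)-1-[(2R,4R,6R)-6-{4-[(tert-butyldimethylsilyl)oxy]but-2-yn-1-yl}-2-(4-methoxyphenyl)-1,3-dioxan-4-yl]-4-phenylbutan-2-yl acetate
Conditions: DDQ (1.2 equiv), 4 Å molecular sieves, CH2Cl2, 0 °C
Reagents that add atoms: none
Why: Anhydrous DDQ oxidises the PMB ether to an oxocarbenium ion that is trapped by the syn-1,3-related C6' hydroxyl (oxidative acetalisation), which should give the cis-2,4,6-trisubstituted 1,3-dioxane with all three substituents equatorial and so masks O6' before the ylide of step 10 is used.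

Step 8
Reactants: 16 (2R)-1-[(2R,4R,6R)-6-{4-[(tert-butyldimethylsilyl)oxy]but-2-yn-1-yl}-2-(4-methoxyphenyl)-1,3-dioxan-4-yl]-4-phenylbutan-2-yl acetate
Product: 17 (2R)-1-[(2R,4R,6R)-6-(4-hydroxybut-2-yn-1-yl)-2-(4-methoxyphenyl)-1,3-dioxan-4-yl]-4-phenylbutan-2-yl acetate
Conditions: HF·pyridine, pyridine, THF, 0 °C to rt
Reagents that add atoms: none
Why: Fluoride cleaves the primary silyl ether (desilylation) while the pyridine buffer should spare the acid-labile acetal and the acetate.

Step 9
Reactants: 17 (2R)-1-[(2R,4R,6R)-6-(4-hydroxybut-2-yn-1-yl)-2-(4-methoxyphenyl)-1,3-dioxan-4-yl]-4-phenylbutan-2-yl acetate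
Product: 18 (2R)-1-[(2R,4R,6R)-2-(4-methoxyphenyl)-6-(4-oxobut-2-yn-1-yl)-1,3-dioxan-4-yl]-4-phenylbutan-2-yl acetate
Conditions: MnO2 (activated, excess), CH2Cl2, rt
Reagents that add atoms: none
Why: Activated MnO2 oxidises propargylic alcohols selectively to ynals under neutral conditions (allylic/propargylic oxidation), so the acetal and acetate should be untouched and the base-sensitive ynal should not isomerise.

Step 10
Reactants: 18 (2R)-1-[(2R,4R,6R)-2-(4-methoxyphenyl)-6-(4-oxobut-2-yn-1-yl)-1,3-dioxan-4-yl]-4-phenylbutan-2-yl acetate; 14 acetaldehyde; 19 (triphenylphosphoranylidene)ketene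
Product: 22 (2R)-1-[(2R,4R,6R)-2-(4-methoxyphenyl)-6-{3-[(2S)-6-oxo-3,6-dihydro-2H-pyran-2-yl]prop-2-yn-1-yl}-1,3-dioxan-4-yl]-4-phenylbutan-2-yl acetate, via β-hydroxy ynal 20 (not isolated), via ester ylide 21 (not isolated)
Conditions: (R)-α,α-bis[3,5-bis(trifluoromethyl)phenyl]-2-pyrrolidinemethanol (20 mol %), CH3CHO (5 equiv), 1,4-dioxane, 4 °C; excess CH3CHO removed in vacuo; then 19 (1.5 equiv), toluene, 60 °C
Reagents that add atoms: none
Why: Proposed new method: the prolinol amine turns acetaldehyde into an enamine that adds to the formyl group of 18 (cross-aldol, C5–C6) to give 20, then the new C6 hydroxyl adds across the cumulated C=C bond of 19 to give the ester-stabilised ylide 21, whose intramolecular Wittig olefination of the C4 aldehyde forms C3=C4 and releases Ph3PO. The closest known reaction types are the diarylprolinol-catalysed cross-aldol of acetaldehyde with alkynyl aldehydes, whose labile aldols are trapped in the same flask by stabilised phosphoranes, and the addition–intramolecular Wittig annulation of hydroxy carbonyl compounds with Ph3P=C=C=O to unsaturated lactones; what is new is their merger, the trapping ylide being assembled on the aldol oxygen itself. The dihydropyranone ring is closed in the olefination event (six-ring closure through an oxaphosphetane, the O1–C2 ester bond already being in place), and only the cis ring olefin can result. C6, the one new stereocentre, is set by the catalyst, whose carbinol OH hydrogen-bonds the ynal carbonyl and so exposes one aldehyde face to the enamine, the remote C4', C6' and C8' centres being too far away to matter. The step needs cross- over self-aldol selectivity and acylation of one hydroxyl only: because C1' is an sp carbon, 18 has no α-hydrogen, cannot form an enamine and is a slim, highly electrophilic acceptor, and because O4' and O6' are locked in the dioxane the C6 hydroxyl is the only one that can add to 19. The amine catalyst is itself taken out by the first portion of 19, hence the excess.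

Step 11
Reactants: 22 (2R)-1-[(2R,4R,6R)-2-(4-methoxyphenyl)-6-{3-[(2S)-6-oxo-3,6-dihydro-2H-pyran-2-yl]prop-2-yn-1-yl}-1,3-dioxan-4-yl]-4-phenylbutan-2-yl acetate
Product: 23 (2R)-1-[(2R,4R,6R)-2-(4-methoxyphenyl)-6-{(2Z)-3-[(2S)-6-oxo-3,6-dihydro-2H-pyran-2-yl]prop-2-en-1-yl}-1,3-dioxan-4-yl]-4-phenylbutan-2-yl acetate
Conditions: H2 (1 atm), Pd/CaCO3 poisoned with Pb(OAc)2 (Lindlar catalyst), quinoline, EtOAc, rt
Reagents that add atoms: none
Why: Lindlar semihydrogenation adds hydrogen syn to the internal alkyne and should stop at the olefin, which fixes the C1'=C2' Z geometry while the conjugated ring olefin and the acetal are left alone on poisoned palladium.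

Step 12
Reactants: 23 (2R)-1-[(2R,4R,6R)-2-(4-methoxyphenyl)-6-{(2Z)-3-[(2S)-6-oxo-3,6-dihydro-2H-pyran-2-yl]prop-2-en-1-yl}-1,3-dioxan-4-yl]-4-phenylbutan-2-yl acetate
Product: 24 (3R,5R,7R,9Z)-5,7-dihydroxy-10-[(2S)-6-oxo-3,6-dihydro-2H-pyran-2-yl]-1-phenyldec-9-en-3-yl acetate (CNP0264384.1)
Conditions: AcOH/THF/H2O (4:1:1), 40 °C
Reagents that add atoms: none
Why: Mild aqueous acid hydrolyses the p-methoxybenzylidene acetal (acetal hydrolysis) and should release the 4',6'-diol without cleaving the secondary acetate, the lactone or the Z-olefin.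

**Compound list**

1 | (S)-epichlorohydrin, (2S)-2-(chloromethyl)oxirane | ClC[C@@H]1CO1 | starting material
2 | 2-methyl-1,3-dithiane | CC1SCCCS1 | starting material
3 | 2-lithio-2-methyl-1,3-dithiane | [Li]C1(C)SCCCS1 | intermediate
4 | lithium (2S)-1-chloro-3-(2-methyl-1,3-dithian-2-yl)propan-2-olate | CC1(C[C@@H](CCl)O[Li])SCCCS1 | intermediate
5 | 2-methyl-2-{[(2S)-oxiran-2-yl]methyl}-1,3-dithiane | CC1(C[C@H]2CO2)SCCCS1 | intermediate
6 | tert-butyldimethyl(prop-2-yn-1-yloxy)silane | C#CCO[Si](C)(C)C(C)(C)C | starting material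
7 | lithium acetylide of 6 | [Li]C#CCO[Si](C)(C)C(C)(C)C | intermediate
8 | (2R)-6-[(tert-butyldimethylsilyl)oxy]-1-(2-methyl-1,3-dithian-2-yl)hex-4-yn-2-ol | CC1(C[C@H](O)CC#CCO[Si](C)(C)C(C)(C)C)SCCCS1 | intermediate
9 | tert-butyl({(5R)-5-[(4-methoxybenzyl)oxy]-6-(2-methyl-1,3-dithian-2-yl)hex-2-yn-1-yl}oxy)dimethylsilane | CC1(C[C@H](OCc2ccc(OC)cc2)CC#CCO[Si](C)(C)C(C)(C)C)SCCCS1 | intermediate
10 | (4R)-8-[(tert-butyldimethylsilyl)oxy]-4-[(4-methoxybenzyl)oxy]oct-6-yn-2-one | CC(=O)C[C@H](OCc1ccc(OC)cc1)CC#CCO[Si](C)(C)C(C)(C)C | intermediate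
11 | 3-phenylpropanal | O=CCCc1ccccc1 | starting material
12 | dicyclohexylboron enolate of 10 (methyl-side enolate) | C=C(OB(C1CCCCC1)C1CCCCC1)C[C@H](OCc1ccc(OC)cc1)CC#CCO[Si](C)(C)C(C)(C)C | intermediate
13 | (3R,7R)-11-[(tert-butyldimethylsilyl)oxy]-3-hydroxy-7-[(4-methoxybenzyl)oxy]-1-phenylundec-9-yn-5-one (1,5-anti aldol) | O[C@H](CCc1ccccc1)CC(=O)C[C@H](OCc1ccc(OC)cc1)CC#CCO[Si](C)(C)C(C)(C)C | intermediate
14 | acetaldehyde | CC=O | starting material
15 | (3R,5R,7R)-11-[(tert-butyldimethylsilyl)oxy]-5-hydroxy-7-[(4-methoxybenzyl)oxy]-1-phenylundec-9-yn-3-yl acetate | CC(=O)O[C@H](CCc1ccccc1)C[C@H](O)C[C@H](OCc1ccc(OC)cc1)CC#CCO[Si](C)(C)C(C)(C)C | intermediate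
16 | (2R)-1-[(2R,4R,6R)-6-{4-[(tert-butyldimethylsilyl)oxy]but-2-yn-1-yl}-2-(4-methoxyphenyl)-1,3-dioxan-4-yl]-4-phenylbutan-2-yl acetate (4',6'-O-p-methoxybenzylidene acetal, all ring substituents equatorial) | CC(=O)O[C@H](CCc1ccccc1)C[C@H]2C[C@@H](CC#CCO[Si](C)(C)C(C)(C)C)O[C@@H](c3ccc(OC)cc3)O2 | intermediate
17 | (2R)-1-[(2R,4R,6R)-6-(4-hydroxybut-2-yn-1-yl)-2-(4-methoxyphenyl)-1,3-dioxan-4-yl]-4-phenylbutan-2-yl acetate | CC(=O)O[C@H](CCc1ccccc1)C[C@H]2C[C@@H](CC#CCO)O[C@@H](c3ccc(OC)cc3)O2 | intermediate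
18 | (2R)-1-[(2R,4R,6R)-2-(4-methoxyphenyl)-6-(4-oxobut-2-yn-1-yl)-1,3-dioxan-4-yl]-4-phenylbutan-2-yl acetate (ynal) | CC(=O)O[C@H](CCc1ccccc1)C[C@H]2C[C@@H](CC#CC=O)O[C@@H](c3ccc(OC)cc3)O2 | intermediate
19 | (triphenylphosphoranylidene)ketene, Ph3P=C=C=O | O=C=C=P(c1ccccc1)(c1ccccc1)c1ccccc1 | starting material
20 | (2R)-1-[(2R,4R,6R)-6-[(4S)-4-hydroxy-6-oxohex-2-yn-1-yl]-2-(4-methoxyphenyl)-1,3-dioxan-4-yl]-4-phenylbutan-2-yl acetate (β-hydroxy ynal) | CC(=O)O[C@H](CCc1ccccc1)C[C@H]2C[C@@H](CC#C[C@@H](O)CC=O)O[C@@H](c3ccc(OC)cc3)O2 | intermediate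
21 | (triphenylphosphoranylidene)acetate ester of 20 at the C6 oxygen (ester ylide, 6S) | CC(=O)O[C@H](CCc1ccccc1)C[C@H]2C[C@@H](CC#C[C@@H](OC(=O)C=P(c3ccccc3)(c3ccccc3)c3ccccc3)CC=O)O[C@@H](c4ccc(OC)cc4)O2 | intermediate
22 | (2R)-1-[(2R,4R,6R)-2-(4-methoxyphenyl)-6-{3-[(2S)-6-oxo-3,6-dihydro-2H-pyran-2-yl]prop-2-yn-1-yl}-1,3-dioxan-4-yl]-4-phenylbutan-2-yl acetate | CC(=O)O[C@H](CCc1ccccc1)C[C@H]2C[C@@H](CC#C[C@@H]3CC=CC(=O)O3)O[C@@H](c4ccc(OC)cc4)O2 | intermediate
23 | (2R)-1-[(2R,4R,6R)-2-(4-methoxyphenyl)-6-{(2Z)-3-[(2S)-6-oxo-3,6-dihydro-2H-pyran-2-yl]prop-2-en-1-yl}-1,3-dioxan-4-yl]-4-phenylbutan-2-yl acetate | CC(=O)O[C@H](CCc1ccccc1)C[C@H]2C[C@@H](C/C=C\[C@@H]3CC=CC(=O)O3)O[C@@H](c4ccc(OC)cc4)O2 | intermediate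
24 | (3R,5R,7R,9Z)-5,7-dihydroxy-10-[(2S)-6-oxo-3,6-dihydro-2H-pyran-2-yl]-1-phenyldec-9-en-3-yl acetate (CNP0264384.1) | CC(=O)O[C@H](CCc1ccccc1)C[C@H](O)C[C@H](O)C/C=C\[C@@H]1CC=CC(=O)O1 | target

**Step count and risks**

Total step count: 12. Longest linear sequence: 12 steps (from 1 or 2 to 24); all other building blocks (6, 11, 14, 19, the catalyst) are commercial.

Steps most likely to fail:

1. Step 10 (proposed new method). The β-hydroxy aldehyde may lose water to the enynal while it is warmed with the ylide. The amine may isomerise the ynal through its propargylic CH2. Addition of the secondary hydroxyl to the ylide may be too slow, so that intermolecular olefination takes over. The facial sense may also differ from the one assumed. Fallback with known chemistry: it sets out from ynal 18. Brown allylboration with (−)-Ipc2B(allyl) [from (+)-α-pinene; Et2O, −100 °C; ethanolamine work-up to spare the acetate] should give the (S)-enynol F1. Lindlar semihydrogenation of its internal alkyne should give the Z-dienol F2. Acryloyl chloride, Et3N and DMAP (CH2Cl2, 0 °C) should give the acrylate F3. Ring-closing metathesis with the second-generation Grubbs catalyst, (H2IMes)(PCy3)Cl2Ru=CHPh, in CH2Cl2 at 40 °C then closes the same C3=C4 bond between the terminal olefin and the acrylate, leaves the internal Z-olefin alone, and comes back to the route at 23.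

2. Step 11. Hydrogen uptake may not stop at the olefin, the conjugated ring double bond may be partly saturated, or the new olefin may isomerise from Z to E on palladium. Fallback: from 22 directly to 23 with zinc dust activated by Cu(OAc)2 and AgNO3 in MeOH/H2O (rt to 40 °C). This is an electron-transfer/protonation reduction of the oxygen-activated propargylic alkyne that uses no hydrogen gas and cannot run on to the alkane. It makes no new compound (F0) and rejoins at 23.

3. Step 6. The acetyl group may migrate between O8' and O6', or the β-hydroxy ketone may undergo retro-aldol cleavage before hydride transfer. Fallback: it sets out from aldol 13. Evans–Saksena reduction with Me4NBH(OAc)3 (MeCN/AcOH, −30 °C) should give the 6',8'-anti diol F4. Anhydrous DDQ (4 Å molecular sieves, CH2Cl2, 0 °C) then closes the p-methoxybenzylidene acetal onto O6', the only hydroxyl 1,3 to the PMB ether, to give the acetal alcohol F5. Ac2O, pyridine and DMAP acetylate the remaining C8' hydroxyl and return to the route at 16.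

Further compounds
F1 | step 10 | (2R)-1-[(2R,4R,6R)-6-[(4S)-4-hydroxyhept-6-en-2-yn-1-yl]-2-(4-methoxyphenyl)-1,3-dioxan-4-yl]-4-phenylbutan-2-yl acetate, (S)-enynol | CC(=O)O[C@H](CCc1ccccc1)C[C@H]2C[C@@H](CC#C[C@@H](O)CC=C)O[C@@H](c3ccc(OC)cc3)O2
F2 | step 10 | (2R)-1-[(2R,4R,6R)-6-[(2Z,4S)-4-hydroxyhepta-2,6-dien-1-yl]-2-(4-methoxyphenyl)-1,3-dioxan-4-yl]-4-phenylbutan-2-yl acetate, Z-dienol | CC(=O)O[C@H](CCc1ccccc1)C[C@H]2C[C@@H](C/C=C\[C@@H](O)CC=C)O[C@@H](c3ccc(OC)cc3)O2
F3 | step 10 | acrylate of F2 at the C6 oxygen (6S, 1'Z) | CC(=O)O[C@H](CCc1ccccc1)C[C@H]2C[C@@H](C/C=C\[C@@H](OC(=O)C=C)CC=C)O[C@@H](c3ccc(OC)cc3)O2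
F0 | step 11 | none | none
F4 | step 6 | (3R,5S,7R)-11-[(tert-butyldimethylsilyl)oxy]-7-[(4-methoxybenzyl)oxy]-1-phenylundec-9-yne-3,5-diol (6',8'-anti diol, same spatial arrangement as in 15) | O[C@H](CCc1ccccc1)C[C@H](O)C[C@H](OCc1ccc(OC)cc1)CC#CCO[Si](C)(C)C(C)(C)C
F5 | step 6 | C8' alcohol corresponding to acetate 16 (same configuration at every centre, cis-2,4,6 dioxane) | O[C@H](CCc1ccccc1)C[C@H]2C[C@@H](CC#CCO[Si](C)(C)C(C)(C)C)O[C@@H](c3ccc(OC)cc3)O2
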